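I follow YxJa.

| flask | Yx | Ez | Dw | time |
|---|---|---|---|---|
| spring | 6.0 mM | 1.80 equiv | 5.1 mM (held) | 6.0 d |
| midnight | 20 mM | 1.80 equiv | 5.1 mM (held) | 6.0 d |
| dawn | 60 mM | 1.80 equiv | 5.1 mM (held) | 6.0 d |

1. amount of EzYxJa at the end, in percent of the Yx charged for spring, midnight, dawn, in this order
2. the shape of the row from first to last (hardly changes / rises, then falls / falls, then rises / falls all the way / rises all the way)

- percent here means Yx units held: one YxYxJa counts as two
- what is said of EzYxJa includes Ul
- Ul is a solid; its amount is given per volume of the solution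
- at the start none of Ja is dissolved
- "hardly changes" means that all values lie within two and a half points (for a concentration: within two and a half percent of the largest)
- run time (spring): 6.0 d

    Dw ⇌ Ja, rate k1*(csat - [Ja]) (k1 = 0.043 h⁻¹, csat = 5.1 mM)
    Ez + YxJa → EzYxJa (k2 = 0.33 M⁻¹ h⁻¹)
    Yx + YxJa → YxYxJa (k3 = 0.49 M⁻¹ h⁻¹)
    Yx + Ja → YxJa (k4 = 3.0 M⁻¹ h⁻¹)
    Ul ⇌ EzYxJa, rate k5*(cs5 - [EzYxJa]) while solid is left; crystals form when [EzYxJa] > cs5 (cs5 = 20 mM, k5 = 1.8 h⁻¹)

Dw dissolves as Ja, Ja turns Yx into YxJa, and YxJa then meets either Ez, giving EzYxJa, or more Yx, giving YxYxJa.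

Which way does YxJa go? I divide one rate by the other, so that YxJa and time drop out. What remains is the split, the rate of YxJa with Ez over its rate with Yx, a selectivity factor. At the charge, Ez stands at 1.80 equiv of Yx, so concentration cancels and the split is 1.21 in spring and in dawn, and in midnight too. So 54.8% of the YxJa that reacts at the start gives EzYxJa, and the split at the charge does not separate the flasks.

Does YxJa react in time? In spring its half-life by Ez, with Ez as charged, is 8.1 d, longer than the run, so I expect YxJa still waiting at the end of spring. In midnight that half-life is 2.43 d, shorter than the run.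

Does enough gas arrive? With Ja held at zero, the run would take up 31.6 mM. That exceeds the midnight charge of Yx, but in dawn it is 52.6% of the charge. Multiplied by the share, this gives about 28.8% for dawn, and dissolved Ja can lower it. So I commit to a row that rises, then falls.

The forecast gives 19%, 29% and 21%, rises, then falls, since “the yield peaks in the middle”, and its dawn value lies below mine.

The simulation gives 16.4%, 26.2% and 20.0%: rises, then falls.

In dawn at 3.00 d, Yx stands at 74.9% and Ez at 95.4% of its charge, so the split has grown to 1.54; one YxYxJa counts as two Yx, so this split gives 0.770 for EzYxJa over YxYxJa in percent, and the end of dawn reads 0.800. In midnight at 3.00 d, with Yx at 59.8% and Ez at 95.0%, the same reckoning gives 0.962, and the end of midnight reads 1.07.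

The numbers of this flask belong to no real substance; the flask was simulated.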